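Read the two runs, then reckon what each flask can still do.

| flask | substrate | coupling partner | free catalyst | second catalyst | temperature | remark | time |
|---|---|---|---|---|---|---|---|
| birch | 0.0010 M | 1.5 equiv | 8.8 mol% | 2 mol% | 35 °C | the very flask that is asked about, followed so far |  |
| alder | 0.0010 M | 1.5 equiv | 8.8 mol% | 2 mol% | 41 °C | run made earlier |  |
| flask | 0.0010 M | 1.50 equiv | 8.8 mol% | 2 mol% | 35 °C |  | 6.0 min |

- birch (time / min: product / %, substrate / %): 1.33: 71.6, 27.9; 2.50: 71.4, 27.6; 4.00: 72.0, 28.1; 5.00: 72.1, 28.5; 6.00: 72.1, 27.6
- alder (time / min: product / %, substrate / %): 1.33: 58.8, 41.2; 2.50: 57.0, 41.0; 4.00: 57.7, 40.1; 5.00: 58.4, 42.0; 6.00: 58.3, 42.4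

(each reading ± 0.5 percentage points)

- alpha: at 6.0 min take out 90% of the product then present, then wait 3.0 min
- beta: change nothing and wait 3.0 min more
- theta: at 6.0 min add coupling partner, 50.0% of the amount charged, then wait 3.0 min
- eta: at 6.0 min add free catalyst, 50.0% of the amount charged, then wait 3.0 min
- delta: at 6.0 min raise the temperature by 20 K, then wait 3.0 min

- product taken out counts as made
- "the catalyst" is free catalyst with its forms; second catalyst is a second catalyst
- additions bring no volume worth counting

- product, in percent of the substrate first charged, at 6.0 min
- which option adds most product ("none" when 2 percentage points or less is all one gets) (alpha / beta / theta / eta / delta / none)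
- product present, with what was taken out counted in, in percent of the substrate first charged, after theta
- product present, with what was taken out counted in, in percent of the substrate first charged, after eta

1. Apply the bench rule first: with coupling partner in excess, substrate is the limiting reagent, so product should climb towards the substrate charged.

2. Find the border of that rule. The birch flask is flat from 1.33 min, at 71.8% product and 27.9% substrate. Its coupling partner charge is 2.09 times the product made, taking one partner per product. Neither charge is used up, so the rule stops here.

3. Choose a reading. The alder flask, hotter, stops with 41.3% substrate, more than the birch flask. Flatness alone is shared by an equilibrium and a dying catalyst, so it does not choose between them. Take the dying catalyst as your working reading.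

4. Integrate. Let substrate fall at a rate proportional to substrate and free catalyst, and let free catalyst decay first order. Then the logarithm of substrate falls by a finite total: ln(substrate charged / substrate left) = rate constant × catalyst charged / decay constant. The birch readings give 1.28 for this logarithm. Call it the catalyst reach; on this reading it grows in step with catalyst added.

5. Spend the reach. On this reading, alpha, beta, theta and delta add nothing, so 71.8% stands at 6.0 min and after theta. Eta adds 50.0% of the catalyst charge, hence 50.0% of the reach. Substrate falls to 14.7% and product reaches 85.2%. That gain of 13 percentage points exceeds the margin, so choose eta.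

6. Set this beside the forecast, which rests on “a fast, exothermic reversible equilibrium” and gives 72% now, alpha as best, 82.5% after theta and 72% after eta.

7. Read the result. The flask gives 71.8%, and eta is best at 85.0%, a gain of 13 points, while theta stays at 71.8%. At 6.00 min free catalyst stands at 0% and spent catalyst at 100%. Counting the rest after eta as substrate, 50.0% more catalyst delivered 0.485 of the reach.

    coupling partner + second catalyst + intermediate → second catalyst + product (k = 5.26 × 10⁶ M⁻² s⁻¹, Ea = 14.0 kJ mol⁻¹)
    coupling partner ⇌ dormant form (K = 0.242, k = 0.154 s⁻¹, Ea = 71.0 kJ mol⁻¹, ΔH = −45.0 kJ mol⁻¹)
    substrate + free catalyst → free catalyst + intermediate (k = 1010 M⁻¹ s⁻¹, Ea = 41.0 kJ mol⁻¹)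
    free catalyst → spent catalyst (k = 0.0702 s⁻¹, Ea = 91.0 kJ mol⁻¹)
    (constants at 35 °C)

8. Try the neighbour at 60 °C. The reach fell from 1.28 at 35 °C to 0.883 at 41 °C; continuing that factor gives 0.276, hence 24.1% product. The computed neighbour gives 25.4% product, with 74.6% substrate.

The earlier runs and the new flask come from a simulation with made-up constants, noise included.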